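Line 1 – Feature: ring B bears oxygen on four adjacent carbons, C2', C3', C4' and C5', beside the unsubstituted C6' and the chromone-bearing C1'. These four carbons are read as the ring carbons of dimethyl squarate 8 (its C=O carbons become C2' and C5', its C–OMe carbons C3' and C4'), and C1'/C6' as the two carbons of an alkyne.
Line 2 – Target 15 is traced back through the 2'- and 5'-O-methyl bonds to hydroquinone 14 and quinone 13.
Line 3 – Key disconnection C1'–C2': 13 comes from alkynylcyclobutenol 10 by thermal ring opening to an enynylketene and six-membered reclosure (Moore cyclisation).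
Line 4 – 10 is cut between chromone C2 and the alkyne into 2-iodochromone 7 (three steps from 1,2,3,5-tetramethoxybenzene 1) and ethynylcyclobutenol 9 (one step from 8). The halves are joined by Sonogashira coupling.
Line 5 – Ring order: ring A is present in 1, ring C (pyranone) is closed in step 2, ring B is closed last in step 6.

Key step: step 6

Remark: 15 has no stereocentre. The carbinol carbon of 9 and 10 is the only stereocentre on the route; it is made racemic and is destroyed in step 6, so no stereocontrol is required.

Step 1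
Reactants: 1 1,2,3,5-tetramethoxybenzene
Product: 3 1-(2-hydroxy-3,4,6-trimethoxyphenyl)ethanone, via tetramethoxyacetophenone 2 (not isolated)
Conditions: AcCl, AlCl3, Et2O, 0 to 23 °C; ice-water
Reagents that add atoms: acetyl chloride, CC(=O)Cl
Why: Friedel–Crafts acylation occurs at one of the two equivalent free positions of the electron-rich arene, and AlCl3 chelated to the new carbonyl then cleaves an ortho methyl ether, preferentially the one squeezed between the acetyl group and a neighbouring methoxy group, which places the phenol next to the future C8 methoxy group.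

Step 2
Reactants: 3 1-(2-hydroxy-3,4,6-trimethoxyphenyl)ethanone
Product: 5 5,7,8-trimethoxy-4H-chromen-4-one, via enaminone 4 (not isolated)
Conditions: Me2NCH(OMe)2, toluene, 100 °C; evaporate; conc. HCl, CH2Cl2, 40 °C
Reagents that add atoms: N,N-dimethylformamide dimethyl acetal, COC(OC)N(C)C
Why: Enaminone route to 2,3-unsubstituted chromones, in which the methyl ketone condenses with the amide acetal and acid then drives 6-endo-trig attack of the phenol on the enaminone β-carbon with loss of dimethylamine, closing ring C.

Step 3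
Reactants: 5 5,7,8-trimethoxy-4H-chromen-4-one
Product: 7 2-iodo-5,7,8-trimethoxy-4H-chromen-4-one, via chromon-2-ylzinc chloride 6 (not isolated)
Conditions: TMPZnCl·LiCl, THF, 25 °C; I2, THF, 0 °C
Reagents that add atoms: iodine, [I][I]
Why: Regioselective C–H zincation of a chromone with a hindered zinc amide, which in the absence of a carbonyl-bound Lewis acid removes the most acidic proton at C2 next to the ring oxygen, gives a covalent organozinc that leaves the pyranone carbonyl alone and is iodinated by I2 (metalation–iodinolysis).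

Step 4
Reactants: 8 dimethyl squarate
Product: 9 rac-4-ethynyl-4-hydroxy-2,3-dimethoxycyclobut-2-en-1-one
Conditions: HC≡CMgBr (0.5 M in THF), THF, −78 to −20 °C; aq. NH4Cl
Reagents that add atoms: ethynylmagnesium bromide, C#C[Mg]Br
Why: 1,2-Addition of an alkynyl Grignard reagent to one of the two equivalent strained carbonyl groups of the squarate ester stops after one addition because the remaining carbonyl is a vinylogous ester next to an alkoxide, and the new carbinol centre is formed racemic, which is harmless since it is erased in step 6.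

Step 5
Reactants: 7 2-iodo-5,7,8-trimethoxy-4H-chromen-4-one; 9 rac-4-ethynyl-4-hydroxy-2,3-dimethoxycyclobut-2-en-1-one
Product: 10 rac-4-hydroxy-2,3-dimethoxy-4-[(5,7,8-trimethoxy-4-oxo-4H-chromen-2-yl)ethynyl]cyclobut-2-en-1-one
Conditions: Pd(PPh3)4 (5 mol %), CuI (10 mol %), iPr2NEt, THF, 23 °C, argon; then silica gel and activated carbon to strip metal traces
Reagents that add atoms: none
Why: Sonogashira coupling, in which the β-iodoenone-type carbon–iodine bond of 7 adds to zerovalent palladium at room temperature, far below the ring-opening temperature of the cyclobutenone, the hindered tertiary amine cannot displace the vinylogous ester methoxy groups, and joining the halves in this way keeps strong base and alkoxide away from the chromone.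

Step 6
Reactants: 10 rac-4-hydroxy-2,3-dimethoxy-4-[(5,7,8-trimethoxy-4-oxo-4H-chromen-2-yl)ethynyl]cyclobut-2-en-1-one
Product: 13 2-(5,6-dimethoxy-1,4-benzoquinon-2-yl)-5,7,8-trimethoxy-4H-chromen-4-one, via enynylketene 11 (not isolated), via aryl-phenoxyl diradical 12 (not isolated)
Conditions: p-xylene (0.01 M), 138 °C, argon
Reagents that add atoms: none
Why: This is a Moore cyclisation, the known thermal ring expansion of squarate-derived 4-alkynyl-4-hydroxycyclobutenones (aryl-substituted alkynes included) to 1,4-benzoquinones. Heat breaks the C1–C4 bond of the cyclobutenone in a conrotatory four-electron electrocyclic opening, and because the C4 hydroxyl donor prefers to rotate outward the alkynyl arm turns inward, giving enynylketene 11 with alkyne and ketene cis on the central double bond. The ketene carbon (future C2') then bonds to the chromone-bearing alkyne carbon (future C1') in a 6-endo-dig closure that creates ring B as the σ-aryl/phenoxyl diradical 12, and formal passage of the hydroxyl hydrogen to the radical centre at C6' delivers quinone 13. No stereocentre is formed and the racemic carbinol centre of 10 vanishes. Two selectivities are needed: inward placement of the alkyne, which the hydroxyl group secures, and 6-endo over 5-exo closure, which is supported by the aromaticity gained in 12 and by the small atoms (O1 and C3–H) flanking chromone C2. Since the conjugating chromonyl group also stabilises the vinyl radical of the 5-exo path, this second selectivity is not fully secured and is the accepted risk of the route, so dilution, exclusion of oxygen and a metal-free sample of 10 are used to close the avoidable side channels.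

Step 7
Reactants: 13 2-(5,6-dimethoxy-1,4-benzoquinon-2-yl)-5,7,8-trimethoxy-4H-chromen-4-one
Product: 14 2-(2,5-dihydroxy-3,4-dimethoxyphenyl)-5,7,8-trimethoxy-4H-chromen-4-one
Conditions: Na2S2O4, THF–H2O, 23 °C, argon
Reagents that add atoms: none
Why: Dithionite reduction of a 1,4-benzoquinone to its hydroquinone is fast in aqueous-organic medium and touches neither the chromone enone nor the aryl methyl ethers.

Step 8
Reactants: 14 2-(2,5-dihydroxy-3,4-dimethoxyphenyl)-5,7,8-trimethoxy-4H-chromen-4-one
Product: 15 5,7,8-trimethoxy-2-(2,3,4,5-tetramethoxyphenyl)-4H-chromen-4-one (CNP0482056.0)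
Conditions: Me2SO4, K2CO3, acetone, 56 °C, argon
Reagents that add atoms: dimethyl sulfate, COS(=O)(=O)OC
Why: Williamson-type O-methylation of both phenols with dimethyl sulfate and anhydrous carbonate, run under argon so that the hydroquinone is not re-oxidised and without water so that ring C is not opened, should give the heptamethyl ether.

Compound list
1 | 1,2,3,5-tetramethoxybenzene | COc1cc(OC)c(OC)c(OC)c1 | starting material
2 | 1-(2,3,4,6-tetramethoxyphenyl)ethanone | CC(=O)c1c(OC)cc(OC)c(OC)c1OC | intermediate
3 | 1-(2-hydroxy-3,4,6-trimethoxyphenyl)ethanone | CC(=O)c1c(OC)cc(OC)c(OC)c1O | intermediate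
4 | (E)-3-(dimethylamino)-1-(2-hydroxy-3,4,6-trimethoxyphenyl)prop-2-en-1-one | CN(C)/C=C/C(=O)c1c(OC)cc(OC)c(OC)c1O | intermediate
5 | 5,7,8-trimethoxy-4H-chromen-4-one | COc1cc(OC)c2c(=O)ccoc2c1OC | intermediate
6 | (5,7,8-trimethoxy-4-oxo-4H-chromen-2-yl)zinc chloride | COc1cc(OC)c2c(=O)cc([Zn]Cl)oc2c1OC | intermediate
7 | 2-iodo-5,7,8-trimethoxy-4H-chromen-4-one | COc1cc(OC)c2c(=O)cc(I)oc2c1OC | intermediate
8 | dimethyl squarate (3,4-dimethoxycyclobut-3-ene-1,2-dione) | COC1=C(OC)C(=O)C1=O | starting material
9 | rac-4-ethynyl-4-hydroxy-2,3-dimethoxycyclobut-2-en-1-one | COC1=C(OC)C(O)(C#C)C1=O | intermediate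
10 | rac-4-hydroxy-2,3-dimethoxy-4-[(5,7,8-trimethoxy-4-oxo-4H-chromen-2-yl)ethynyl]cyclobut-2-en-1-one | COC1=C(OC)C(O)(C#Cc2cc(=O)c3c(OC)cc(OC)c(OC)c3o2)C1=O | intermediate
11 | (3Z)-4-hydroxy-2,3-dimethoxy-6-(5,7,8-trimethoxy-4-oxo-4H-chromen-2-yl)hexa-1,3-dien-5-yn-1-one (enynylketene, alkyne cis to the ketene) | COC(=C=O)/C(OC)=C(/O)C#Cc1cc(=O)c2c(OC)cc(OC)c(OC)c2o1 | intermediate
12 | ring B σ-aryl/phenoxyl diradical (oxygen-centred radical on C2', carbon-centred radical at C6', OH on C5') | COc1c(OC)c(O)[c]c(-c2cc(=O)c3c(OC)cc(OC)c(OC)c3o2)c1[O] | intermediate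
13 | 2-(5,6-dimethoxy-1,4-benzoquinon-2-yl)-5,7,8-trimethoxy-4H-chromen-4-one | COC1=C(OC)C(=O)C(-c2cc(=O)c3c(OC)cc(OC)c(OC)c3o2)=CC1=O | intermediate
14 | 2-(2,5-dihydroxy-3,4-dimethoxyphenyl)-5,7,8-trimethoxy-4H-chromen-4-one | COc1c(O)cc(-c2cc(=O)c3c(OC)cc(OC)c(OC)c3o2)c(O)c1OC | intermediate
15 | 5,7,8-trimethoxy-2-(2,3,4,5-tetramethoxyphenyl)-4H-chromen-4-one | COc1cc(-c2cc(=O)c3c(OC)cc(OC)c(OC)c3o2)c(OC)c(OC)c1OC | target

Total step count: 8. Longest linear sequence: 7 steps (1, 2, 3, 5, 6, 7, 8).

Steps most likely to fail

Step 6. The enynylketene may be diverted into five-membered diradical closure, because the developing vinyl radical is conjugated with the chromone. The fallback sets out from 10 and comes back at 14. It removes the alkyne so that ring B closes by a closed-shell pericyclic path that has no five-membered alternative. Semihydrogenation of 10 (H2, Pd/CaCO3 poisoned with Pb(OAc)2, quinoline, EtOAc, 23 °C) should give racemic (Z)-4-hydroxy-2,3-dimethoxy-4-[2-(5,7,8-trimethoxy-4-oxo-4H-chromen-2-yl)ethenyl]cyclobut-2-en-1-one F1. Heating in toluene at 110 °C opens it, again with the hydroxyl group turning outward, to the dienylketene F2. This undergoes disrotatory six-electron electrocyclisation to the cyclohexadienone F3, forming the same C1'–C2' bond. Enolisation then gives hydroquinone 14 directly, so steps 6 and 7 are both replaced. This is the known ring expansion of 4-alkenyl-4-hydroxycyclobutenones.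

Step 5. The free alkynyl carbinol may undergo a metal-triggered 1,2-acyl shift (ring expansion) or amine-induced retro-addition, or the alkyne may dimerise oxidatively, faster than cross-coupling takes place. The fallback sets out from 9 and comes back at 10. It masks the carbinol before the metals are brought in. Et3SiOTf and 2,6-lutidine in CH2Cl2 at −78 to 0 °C convert 9 into rac-4-ethynyl-2,3-dimethoxy-4-(triethylsilyloxy)cyclobut-2-en-1-one F4, which lacks the O–H needed for both the acyl shift and the retro-addition. Coupling with 7 under Pd(PPh3)4, CuI and iPr2NEt in THF at 23 °C gives the triethylsilyl ether of 10 F5. HF·pyridine in THF at 0 °C then frees 10.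

Step 3. Metalation may be incomplete or go to C3 on this electron-rich chromone, and the carbon–iodine bond may be lost by hydrolysis on work-up. The fallback sets out from 3 and 8 and comes back at 10. C2 receives its carbon substituent while ring C is built, and the carbinol–alkyne bond is made by acetylide addition, so neither 7 nor step 5 is needed.
- Claisen condensation of 3 with diethyl oxalate (NaOEt, EtOH, 78 °C) gives ethyl 4-(2-hydroxy-3,4,6-trimethoxyphenyl)-2,4-dioxobutanoate F6.
- HCl in EtOH cyclodehydrates this to ethyl 5,7,8-trimethoxy-4-oxo-4H-chromene-2-carboxylate F7.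
- NaBH4 in EtOH–THF at 0 °C reduces the activated ester to 2-(hydroxymethyl)-5,7,8-trimethoxy-4H-chromen-4-one F8.
- MnO2 in CH2Cl2 oxidises it to 5,7,8-trimethoxy-4-oxo-4H-chromene-2-carbaldehyde F9.
- A Colvin rearrangement (Me3SiCHN2, LiN(iPr)2, THF, −78 to 0 °C) gives 2-ethynyl-5,7,8-trimethoxy-4H-chromen-4-one F10. It is chosen because its aprotic medium keeps alkoxide away from ring C and from the product enynone.
- LiN(SiMe3)2 in THF at −78 °C forms the lithium acetylide F11, which is added to 8 at −78 °C and quenched cold with aq. NH4Cl to give 10.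

Further compounds
F1 | step 6 | rac-(Z)-4-hydroxy-2,3-dimethoxy-4-[2-(5,7,8-trimethoxy-4-oxo-4H-chromen-2-yl)ethenyl]cyclobut-2-en-1-one | COC1=C(OC)C(O)(/C=C\c2cc(=O)c3c(OC)cc(OC)c(OC)c3o2)C1=O
F2 | step 6 | (3Z,5Z)-4-hydroxy-2,3-dimethoxy-6-(5,7,8-trimethoxy-4-oxo-4H-chromen-2-yl)hexa-1,3,5-trien-1-one (dienylketene) | COC(=C=O)/C(OC)=C(/O)\C=C/c1cc(=O)c2c(OC)cc(OC)c(OC)c2o1
F3 | step 6 | rac-4-hydroxy-2,3-dimethoxy-6-(5,7,8-trimethoxy-4-oxo-4H-chromen-2-yl)cyclohexa-2,4-dien-1-one | COC1=C(OC)C(O)=CC(c2cc(=O)c3c(OC)cc(OC)c(OC)c3o2)C1=O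
F4 | step 5 | rac-4-ethynyl-2,3-dimethoxy-4-(triethylsilyloxy)cyclobut-2-en-1-one | CC[Si](CC)(CC)OC1(C#C)C(=O)C(OC)=C1OC
F5 | step 5 | rac-2,3-dimethoxy-4-(triethylsilyloxy)-4-[(5,7,8-trimethoxy-4-oxo-4H-chromen-2-yl)ethynyl]cyclobut-2-en-1-one | CC[Si](CC)(CC)OC1(C#Cc2cc(=O)c3c(OC)cc(OC)c(OC)c3o2)C(=O)C(OC)=C1OC
F6 | step 3 | ethyl 4-(2-hydroxy-3,4,6-trimethoxyphenyl)-2,4-dioxobutanoate | CCOC(=O)C(=O)CC(=O)c1c(OC)cc(OC)c(OC)c1O
F7 | step 3 | ethyl 5,7,8-trimethoxy-4-oxo-4H-chromene-2-carboxylate | CCOC(=O)c1cc(=O)c2c(OC)cc(OC)c(OC)c2o1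
F8 | step 3 | 2-(hydroxymethyl)-5,7,8-trimethoxy-4H-chromen-4-one | OCc1cc(=O)c2c(OC)cc(OC)c(OC)c2o1
F9 | step 3 | 5,7,8-trimethoxy-4-oxo-4H-chromene-2-carbaldehyde | O=Cc1cc(=O)c2c(OC)cc(OC)c(OC)c2o1
F10 | step 3 | 2-ethynyl-5,7,8-trimethoxy-4H-chromen-4-one | C#Cc1cc(=O)c2c(OC)cc(OC)c(OC)c2o1
F11 | step 3 | lithium (5,7,8-trimethoxy-4-oxo-4H-chromen-2-yl)acetylide | [Li]C#Cc1cc(=O)c2c(OC)cc(OC)c(OC)c2o1
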